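## Analysis of the target

The target 9 is an achiral diaryl ether, C12H5Br5O2, made of two benzene rings joined through one oxygen. Ring A is the phenol ring: C1 carries the hydroxyl, C2 the ether oxygen, C3 the only hydrogen, and C4, C5 and C6 three contiguous bromines. Ring B is a 2,4-dibromophenyl group, with the ether oxygen on C1' and bromines on C2' and C4'. There are no stereocentres, so the whole problem is regiochemistry plus one hindered bond. The sensitive groups are the five aryl C–Br bonds (open to insertion by low-valent copper or palladium, to halogen–lithium exchange and to hydrogenolysis) and the acidic phenol. The synthesis is hard because the O–C2 bond joins two electron-poor, ortho-substituted rings, and because the five bromines must occupy exactly five of the nine open ring positions. Four bromines sit ortho or para to an oxygen on their own ring that can direct them; the fifth, on C5 of ring A, is meta to the hydroxyl carbon C1 and para to the ether carbon C2, and substitution on the arene cannot place it with certainty. The plan rests on the triad C1–OH, C2–OAr, C5–Br of ring A: C1 and C5 stand 1,3 to each other across C6, with C2 next to C1, which is the pattern of a 4-aryloxycyclohexane-1,3-dione, so ring A can be built by a Claisen-type closure around an sp3 carbon C2 that already carries the ether oxygen.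

## Retrosynthetic reasoning

**9 to 8.** The C4–Br and C6–Br bonds are cut first. They are para and ortho to the free hydroxyl at C1, the two positions the phenol itself commands. Forward, two equivalents of electrophilic bromine must enter ring A of 8 without touching C3 or the deactivated ring B.

**8 to 7.** The aromaticity of ring A is removed. The C5 bromine of 8 cannot be introduced reliably on an arene, so ring A is read one oxidation level lower, as cyclohexenone 7: C1 is the carbonyl, C5=C6 the enone double bond with bromine on C5, and C2 an sp3 carbon bearing the aryloxy group. Forward, one equivalent of bromine should dehydrogenate 7 to 8. This merges with the previous disconnection into a single operation (7 to 9).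

**7 to 6.** The C5–Br bond is cut back to a carbonyl. Compound 7 is the vinylogous acyl bromide of the cyclic 1,3-dione 6. Forward, bromide must replace the oxygen on the carbonyl remote from the aryloxy carbon, not the one next to it.

**6 to 3 and 4 (key disconnection).** Two ring bonds are cut: C2–C3 (Michael retron) and C5–C6 (Claisen retron of the 1,3-dicarbonyl). This splits ring A into a three-carbon ketone piece (C6, C1, C2, from 3) and a three-carbon acrylate piece (C3, C4, C5, from 4). These cuts are chosen because all three substituents that define ring A follow from which atom of 3 and 4 becomes which ring carbon: oxygen at C1, aryloxy at C2, and the future bromine at C5. No aryl–oxygen bond has to be formed on a brominated arene. Forward, one base-mediated operation must add the aryloxy-bearing carbon of 3 to 4 and then close the six-membered ring.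

**3 to 1 and 2.** The O–C2 bond is cut while C2 is still an sp3 carbon next to a ketone. It becomes a simple SN2 etherification, and both bromines of ring B arrive in place with commercial 1.

## Alternatives that were turned down

**Alternative 1:** the textbook disconnection, the aryl–oxygen bond between two intact benzene rings.
- Forward key step: a copper-catalysed Ullmann coupling of the two unbrominated partners to 1-methoxy-2-phenoxybenzene A1, fourfold bromination to 1,2-dibromo-4-(2,4-dibromophenoxy)-5-methoxybenzene A2, O-demethylation and a last bromination at C6.
- Why turned down:
  - Four C–Br bonds would be made in one substitution on two rings of similar reactivity. C6' (the second ortho position of ring B) and C3 compete, and mixtures of tetra- and pentabromides would result.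
  - Coupling pre-brominated partners instead asks a zerovalent palladium or monovalent copper catalyst to choose one carbon–halogen bond among several C–Br bonds.
  - A variant by nucleophilic aromatic substitution needs an activating group that the target lacks and must then be exchanged for the hydroxyl.
  - None of these is shorter than four steps.

**Alternative 2:** an aryne on ring A, cutting O–C2 and C3–H.
- Forward key step: fluoride-induced generation of 1,2,3-tribromo-4-methoxy-5,6-didehydrobenzene A4 from 3,4,5-tribromo-2-methoxy-6-(trimethylsilyl)phenyl trifluoromethanesulfonate A3, addition of the phenoxide of 1 across the triple bond, then O-demethylation.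
- Why turned down:
  - The methoxy group beside the triple bond (on C1) polarises it so that a nucleophile adds to the far carbon C3, placing the developing carbanion on C2 next to the inductively withdrawing oxygen. The C4 bromine pulls the other way but more weakly. The aryloxy group is therefore expected mainly on C3, meta to the C1 oxygen.
  - The precursor A3 is a hexasubstituted benzene and is harder to make than the target.

**Alternative 3:** biomimetic oxidative phenol cross-coupling, cutting O–C2 between two phenols.
- Forward key step: one-electron oxidation of a mixture of 1 and 2,3,4-tribromophenol A5, bonding of the phenoxyl oxygen of 1 to the free ortho carbon of A5, and tautomerisation.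
- Why turned down:
  - Radical coupling offers no control over cross- versus homo-coupling, O–C versus C–C bonding, or ortho versus para attack.
  - The para positions of both partners carry bromine, so ipso coupling with loss of bromide to quinoid products competes.
  - A5 is not available by direct bromination of phenol and would need its own synthesis.

Key step: step 2

Assumption: compounds 1, 2 and 4 are commercial; 5, 6 and 7 each carry one stereocentre (the aryloxy-bearing carbon) and are handled as racemates, because this centre becomes an aromatic carbon in step 4.

## Route

Step 1
Reactants: 1 2,4-dibromophenol; 2 chloroacetone (1-chloropropan-2-one)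
Product: 3 1-(2,4-dibromophenoxy)propan-2-one
Conditions: K2CO3, KI (cat.), acetone, reflux
Reagents that add atoms: none
Why: Williamson ether synthesis: the phenoxide of 1 displaces chloride from the activated primary α-halo ketone carbon (SN2, iodide catalysis), so the O–C2 bond forms at an sp3 carbon and no aryl C–Br bond is put at risk.

Step 2
Reactants: 3 1-(2,4-dibromophenoxy)propan-2-one; 4 methyl acrylate
Product: 6 4-(2,4-dibromophenoxy)cyclohexane-1,3-dione (racemic), via methyl 4-(2,4-dibromophenoxy)-5-oxohexanoate 5 (not isolated)
Conditions: KOtBu (2.2 equiv), THF, −10 °C, slow addition of 4 (1.0 equiv), then 20 °C; aq. HCl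
Reagents that add atoms: none
Why: This is a consecutive Michael–Claisen annulation, the known way from substituted acetones and acrylates to 4-substituted cyclohexane-1,3-diones. KOtBu should deprotonate 3 reversibly, and the enolate at the aryloxy-bearing methylene (ring A C2), being the more acidic and more populated one, should add to the β-carbon of 4 (new bond C2–C3) to give 5. Proton transfer then exposes the methyl enolate (C6), which acylates the ester carbonyl (new bond C5–C6) in a 6-(enolexo)-exo-trig closure; closure from the aryloxy carbon would give a four-membered ring and is ruled out. Loss of methoxide and immediate deprotonation of the 1,3-dione by the second equivalent of base make the sequence irreversible. The one new stereocentre (C4 of 6, ring A C2) forms as a racemate without control, which is harmless because it becomes an sp2 carbon in step 4. The selectivity needed is conjugate addition through the aryloxy methylene and not the methyl group (which would put the oxygen between the two carbonyls), and single addition; the acidifying aryloxy group secures the first, slow addition of one equivalent of 4 at low temperature the second. The aryl bromides and the aryl ether are inert to KOtBu in THF at or below room temperature.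

Step 3
Reactants: 6 4-(2,4-dibromophenoxy)cyclohexane-1,3-dione
Product: 7 3-bromo-6-(2,4-dibromophenoxy)cyclohex-2-en-1-one (racemic)
Conditions: (COBr)2 (1.2 equiv), DMF (cat.), CH2Cl2, 0 → 20 °C
Reagents that add atoms: oxalyl bromide, O=C(Br)C(=O)Br
Why: Conversion of a cyclic 1,3-dione into a β-bromo enone by O-activation and addition–elimination of bromide; bromide should enter at C1 of 6 (flanked by two methylenes, future ring A C5) and not at C3, which is shielded and inductively deactivated by the aryloxy-bearing C4, in the same sense in which 4,4-disubstituted cyclohexane-1,3-diones react at the remote carbonyl.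

Step 4
Reactants: 7 3-bromo-6-(2,4-dibromophenoxy)cyclohex-2-en-1-one
Product: 9 2,3,4-tribromo-6-(2,4-dibromophenoxy)phenol (the target), via 5-bromo-2-(2,4-dibromophenoxy)phenol 8 (not isolated)
Conditions: Br2 (3.05 equiv), HBr/AcOH (cat.), CHCl3, 0 → 55 °C
Reagents that add atoms: bromine, BrBr
Why: Brominative aromatisation of a cyclohexenone (bromination through the enol or dienol, loss of HBr, tautomerisation of the dienone) should give phenol 8, which the remaining two equivalents brominate at once ortho (C6) and para (C4) to the hydroxyl by electrophilic aromatic substitution. Every carbon that can be brominated at the ketone stage either ends as C4 or C6 or loses its bromine on aromatisation, C3 is neither enolisable nor activated by the hydroxyl, and ring B is deactivated, so all pathways should converge on 9.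

## Compound list

1 | 2,4-dibromophenol | Oc1ccc(Br)cc1Br | starting material
2 | chloroacetone (1-chloropropan-2-one) | CC(=O)CCl | starting material
3 | 1-(2,4-dibromophenoxy)propan-2-one | CC(=O)COc1ccc(Br)cc1Br | intermediate
4 | methyl acrylate | C=CC(=O)OC | starting material
5 | methyl 4-(2,4-dibromophenoxy)-5-oxohexanoate (racemic, not isolated) | COC(=O)CCC(Oc1ccc(Br)cc1Br)C(C)=O | intermediate
6 | 4-(2,4-dibromophenoxy)cyclohexane-1,3-dione (racemic, largely enolised) | O=C1CC(=O)C(Oc2ccc(Br)cc2Br)CC1 | intermediate
7 | 3-bromo-6-(2,4-dibromophenoxy)cyclohex-2-en-1-one (racemic) | O=C1C=C(Br)CCC1Oc1ccc(Br)cc1Br | intermediate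
8 | 5-bromo-2-(2,4-dibromophenoxy)phenol (not isolated) | Oc1cc(Br)ccc1Oc1ccc(Br)cc1Br | intermediate
9 | 2,3,4-tribromo-6-(2,4-dibromophenoxy)phenol | Oc1c(Oc2ccc(Br)cc2Br)cc(Br)c(Br)c1Br | target

## Step count and risk

Total step count: 4. Longest linear sequence: 4 steps (1 → 3 → 6 → 7 → 9).

**Step 2 (key step).** What may go wrong: conjugate addition through the methyl enolate instead of the aryloxy methylene, a second addition of acrylate to 5 or to the dione anion, or aldol self-condensation of 3. Any of these erodes or misdirects the ring construction. Fallback, setting out from 1 and returning at 6: commercial 3-ethoxycyclohex-2-en-1-one F1 would be deprotonated at C6 with LiN(iPr)2 in THF at −78 °C (the α′-enolate of the Stork–Danheiser sequence) and brominated with N-bromosuccinimide to 6-bromo-3-ethoxycyclohex-2-en-1-one F2. Displacement of the α′-bromide by the phenoxide of 1 (K2CO3, acetone) would give 6-(2,4-dibromophenoxy)-3-ethoxycyclohex-2-en-1-one F3, and aqueous HCl in THF would hydrolyse the vinylogous ester to 6.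

**Step 3.** What may go wrong: delivery of bromide to the carbonyl carbon next to the aryloxy group. This would transpose the enone and, after aromatisation, destroy the ortho relationship of hydroxyl and ether oxygen. Fallback, setting out from 1 and returning at 8, bypassing 6 and 7: nucleophilic aromatic substitution of the phenoxide of 1 on commercial 5-bromo-2-fluorobenzaldehyde F4 (K2CO3, N,N-dimethylacetamide, 110 °C) would give 5-bromo-2-(2,4-dibromophenoxy)benzaldehyde F5. Baeyer–Villiger oxidation with mCPBA would give 5-bromo-2-(2,4-dibromophenoxy)phenyl formate F6, and methanolysis (K2CO3, MeOH) would release 8. Compound 8 would then take up two equivalents of Br2 in AcOH at C4 and C6 to give 9.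

**Step 4.** What may go wrong: stalling at α-bromo ketones through incomplete loss of HBr, solvolytic loss of the aryloxy group at the carbon that carries both bromine and oxygen, hydrolysis of the vinylogous acyl bromide by adventitious water, or over-bromination at C3 or C6'. Fallback, setting out from 7 and returning at 8, separating dehydrogenation from bromination: deprotonation of 7 at C6 with LiN(SiMe3)2 in THF at −78 °C and trapping with PhSeBr would give 3-bromo-6-(2,4-dibromophenoxy)-6-(phenylselanyl)cyclohex-2-en-1-one F7. Oxidation with H2O2 and pyridine in CH2Cl2 would give the selenoxide 3-bromo-6-(2,4-dibromophenoxy)-6-(phenylseleninyl)cyclohex-2-en-1-one F8, whose syn-elimination towards C5 and tautomerisation should deliver 8. Isolated 8 would then be brominated with two equivalents of Br2 in AcOH to 9.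

## Further compounds

F1 | step 2 | 3-ethoxycyclohex-2-en-1-one | CCOC1=CC(=O)CCC1
F2 | step 2 | 6-bromo-3-ethoxycyclohex-2-en-1-one | CCOC1=CC(=O)C(Br)CC1
F3 | step 2 | 6-(2,4-dibromophenoxy)-3-ethoxycyclohex-2-en-1-one | CCOC1=CC(=O)C(Oc2ccc(Br)cc2Br)CC1
F4 | step 3 | 5-bromo-2-fluorobenzaldehyde | O=Cc1cc(Br)ccc1F
F5 | step 3 | 5-bromo-2-(2,4-dibromophenoxy)benzaldehyde | O=Cc1cc(Br)ccc1Oc1ccc(Br)cc1Br
F6 | step 3 | 5-bromo-2-(2,4-dibromophenoxy)phenyl formate | O=COc1cc(Br)ccc1Oc1ccc(Br)cc1Br
F7 | step 4 | 3-bromo-6-(2,4-dibromophenoxy)-6-(phenylselanyl)cyclohex-2-en-1-one | O=C1C=C(Br)CCC1(Oc1ccc(Br)cc1Br)[Se]c1ccccc1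
F8 | step 4 | 3-bromo-6-(2,4-dibromophenoxy)-6-(phenylseleninyl)cyclohex-2-en-1-one | O=C1C=C(Br)CCC1(Oc1ccc(Br)cc1Br)[Se](=O)c1ccccc1
A1 | alternative 1 | 1-methoxy-2-phenoxybenzene | COc1ccccc1Oc1ccccc1
A2 | alternative 1 | 1,2-dibromo-4-(2,4-dibromophenoxy)-5-methoxybenzene | COc1cc(Br)c(Br)cc1Oc1ccc(Br)cc1Br
A3 | alternative 2 | 3,4,5-tribromo-2-methoxy-6-(trimethylsilyl)phenyl trifluoromethanesulfonate | COc1c(Br)c(Br)c(Br)c([Si](C)(C)C)c1OS(=O)(=O)C(F)(F)F
A4 | alternative 2 | 1,2,3-tribromo-4-methoxy-5,6-didehydrobenzene | COC1=C(Br)C(Br)=C(Br)C#C1
A5 | alternative 3 | 2,3,4-tribromophenol | Oc1ccc(Br)c(Br)c1Br
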